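(The numbers are those of an exercise, and the outcome is calculated.)

The flask was a closed, stirred vessel in which G could go two ways.

G 0.020 M; Z 2.8 mol%; time 3.0 min

    G → E (k1 = 0.0063 s⁻¹)
    L → X (k2 = 0.011 s⁻¹)
    G + Z → L + Q (k3 = 2.8 M⁻¹ s⁻¹)
    G + L → Q + L, rate k4*[L]*[G] (k4 = 14 M⁻¹ s⁻¹)

- the average divides the monomer in chains by the number of chains begun, living and dead together
- run time (flask): 3.0 min

* whether the average number of monomer units in a chain (chains begun, living or dead) reaches 3.0 by 3.0 min (yes / no)
* average number of monomer units in a chain (chains begun, living or dead) at 3.0 min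

I carried one quantity, the break-even end concentration [L]\* = k1/k4, which came to 4.50 × 10⁻⁴ M. At this [L], the pseudo-first-order loss of G by growth on L matches its loss to E, and [G] cancels from the comparison. I then took the settings in turn.

1. Loading: it gave [Z]₀ = 5.60 × 10⁻⁴ M, the most ends I allowed, and I counted that many chains. Z had a lifetime of about 17.9 s at charged G, shorter than the 90.9 s of an end, so I treated the ends as started at once.
2. Time: over 3.0 min, decay at k2 gave a mean [L] of 2.44 × 10⁻⁴ M, less than [L]\*. So I put the formation of E at 1.85 times chain growth.
3. G charge: I estimated 17.4 % of G left, so I put 0.00580 M into growth.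
4. Length: with the first unit of each chain added, I got 11.4, more than 3.0.

The forecast said yes and 11.1, with a range of 10.3 to 11.9, on the ground that “The chain count is set by how much Z is used up”. Its central value was lower than mine.

The flask gave yes and 11.3, and the length passed 3.0 at 0.239 min. At 3.00 min, [L] in the flask stood at 1.02 × 10⁻⁴ M, less than [L]\*, and the quotient [L]\*/[L] was 4.41, while G was going to E 4.4 times as fast as to growth, up from 1.3 at 0.881 min. By 3.00 min, E in the flask held 51.2 % of the G charged and Q held 31.4 %.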